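**The ratio.** Divide the product formed, in M, by the spent carrier charged and by the time. The ratio is a turnover frequency: how many molecules of product each carrier has made per minute.

| flask | substrate | salt in the second phase | spent carrier | added ligand | remark | time | volume of the second phase over the first |
|---|---|---|---|---|---|---|---|
| ochre | 0.10 M | 0.30 M | 3.4 mM | 8.3 mM | run made earlier |  |  |
| grey | 0.10 M | 0.30 M | 7.5 mM | 8.3 mM | run made earlier |  |  |
| blue | 0.10 M | 0.60 M | 5 mM | 8.3 mM | run made earlier |  |  |
| flask | 0.10 M | 0.300 M | 5.0 mM | 8.3 mM |  | 10 min | 1.0 |

- ochre (time / min: product / %, crystals / %, substrate / %): 0.500: 0.7, 0.5, 99.0; 0.667: 0.8, 0, 98.3; 1.00: 0.9, 0.2, 98.2; 1.50: 2.2, 0, 96.7; 2.50: 3.8, 0.4, 97.3; 4.00: 5.1, 0, 94.9; 6.00: 6.4, 0, 93.6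
- grey (time / min: product / %, crystals / %, substrate / %): 0.500: 1.6, 0, 98.0; 0.667: 1.9, 0.1, 97.7; 1.00: 3.1, 0.7, 96.7; 1.50: 5.0, 0.4, 94.6; 2.50: 8.1, 0, 92.0; 4.00: 11.2, 0, 88.0; 6.00: 16.0, 0.2, 84.2
- blue (time / min: product / %, crystals / %, substrate / %): 0.500: 1.3, 0.4, 98.0; 0.833: 3.4, 0, 97.0; 1.50: 3.2, 1.0, 95.8; 3.00: 6.4, 0, 92.4; 6.00: 12.1, 0, 88.7

(readings scatter by 0.5 percentage points)

- what is said of product includes crystals
- charges count per volume of the first phase; a concentration in a rate is the amount of a species over the volume of its own phase; every rate counts per litre of the first phase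
- crystals is a solid; its amount is given per volume of the solution
- the earlier runs were read with a standard deviation of 0.5 percentage points
- the earlier runs hold the two phases in the same ratio of volumes as the flask asked about

* how much product and crystals together there is at 10 min, in percent of the substrate charged
* concentration of product in solution at 10 min, in percent of saturation

**First minutes.** Take the ochre and grey runs, whose salt matches the flask, and set blue aside. At 6.00 min they give 0.314 min⁻¹ and 0.356 min⁻¹, so product roughly follows the carrier charge, and the two can be pooled. Pooled up to 2.50 min, the ratio reads 0.437 min⁻¹.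

**The middle.** Up to 6.00 min the pooled mean is 0.343 min⁻¹. Between 4.00 min and 6.00 min the rate reads 0.280 min⁻¹. That is a fall of 35.9%, larger than the 15.8% of substrate grey has lost, so substrate loss is too small to account for the whole fall.

**The end.** Carry the late rate on to 10 min, and weigh the two stretches by their times. This gives 0.317 min⁻¹: call it m, the mean turnover frequency up to the asked time. Multiply m by the carrier charge and the time, and divide by the substrate charge: my reckoning for the flask gives 15.9%. Now check the error of the mean. The early mean held throughout gives 17.1%, the late rate throughout 14.0%. Grey's crystals read 0.2%, inside the scatter of 0.5 percentage points, at a product reading of 16.0%, about my figure, so expect none in the flask; saturation stays unread.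

**The forecast.** It says 15%, below my 15.9%, and 65% of saturation, holding that “the slowing looks time-driven, not product-driven”.

**The result.** The flask gives 14.9%, at 40.2% of saturation, so the forecast's saturation stood 25 points high.

    added ligand + fresh carrier ⇌ idle complex (K = 650 M⁻¹, k = 140 M⁻¹ min⁻¹)
    substrate + fresh carrier → product + spent carrier (k = 13.0 M⁻¹ min⁻¹)
    spent carrier + salt in the second phase ⇌ fresh carrier + spent salt in the second phase (K = 2.70, k = 7.80 M⁻¹ min⁻¹)
    crystals ⇌ product, rate k4*(cs4 - [product]) while solid is left; crystals form when [product] > cs4 (solubility = 37.0 mM, k = 13.0 min⁻¹)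

Idle complex holds 32.7% of the catalyst at 1.00 min and 67.5% at 10.0 min. Apply m to a neighbour flask charged with 0.020 M of spent carrier: it predicts 63.5%. That neighbour flask gives 67.4%, with 30.1% of the substrate charged standing as crystals, counted in that figure.

The runs were computed with constants of no real substance; noise was put on by code.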